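The nine-membered ring is not cyclised but grown from a cyclopentane: C5–C6 is disconnected and C3–C8 reconnected. The feature used is the array C8(=CH2, a masked ketone)–C7–C6–C5–C4(O,CH3)–C3: the carbonyl carbon sits three bonds from C5, with C3=C4 as a latent δ,ε-alkene, the signature of an oxy-Cope product. One alkoxide [3,3] shift forms C5–C6, cleaves C3–C8, expands five to nine and sets C5. Its precursor is a 2-exo-vinyl-3-exo-alkenyl-6,6-dimethylbicyclo[3.2.0]heptan-2-ol that already holds the cyclobutane, C1' with isobutyl, and ring A as its methyl enol ether. Acid closure of a ring-A oxygen onto C4 and methylenation finish the synthesis.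

Key step: step 10

Remark: core atoms carry caryophyllane numbers (bicycloheptane C5 = C1, C1 = C9, C2 = C8, C3 = C3; C1' is the side-chain methine; ring A is the syncarpic unit); exo means the convex face, syn to the bridgehead hydrogens; the ligand enantiomer in step 4 is assumed to be the one that gives (R)-C1'.

Step 1
Reactants: 1 cyclopent-2-en-1-one; 2 isobutylene
Product: 3 rac-cis-6,6-dimethylbicyclo[3.2.0]heptan-2-one
Conditions: hν (medium-pressure Hg lamp, Pyrex), excess 2, CH2Cl2, −78 °C; distillation
Reagents that add atoms: none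
Why: Enone–alkene [2+2] photocycloaddition through the triplet enone and a 1,4-biradical should favour the head-to-tail adduct (CMe2 on the β-carbon), and a four–five fusion can only be cis, so the two bridgeheads are set relative to each other; the head-to-head isomer is removed by distillation.

Step 2
Reactants: 3 rac-cis-6,6-dimethylbicyclo[3.2.0]heptan-2-one
Product: 4 (1R,5R)-6,6-dimethylbicyclo[3.2.0]heptan-2-one
Conditions: preparative SFC, amylose tris(3,5-dimethylphenylcarbamate) phase, CO2/i-PrOH
Reagents that add atoms: none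
Why: Resolution by chromatography on a chiral stationary phase needs no derivatisation of the rigid ketone; the (1R,5R) antipode, identified by its chiroptical data, carries C1 of the target.

Step 3
Reactants: 5 syncarpic acid; 6 isovaleraldehyde
Product: 7 2-(3-methylbutylidene)-4,4,6,6-tetramethylcyclohexane-1,3,5-trione
Conditions: L-proline (cat.), MgSO4, CH2Cl2, 0 °C to rt; used crude at once
Reagents that add atoms: none
Why: Knoevenagel condensation at the acidic C2 methylene of the trione gives the doubly activated enetrione, which is symmetrical (no E/Z issue) and is not stored because it is a strong Michael acceptor.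

Step 4
Reactants: 7 2-(3-methylbutylidene)-4,4,6,6-tetramethylcyclohexane-1,3,5-trione
Product: 8 5-hydroxy-2,2,6,6-tetramethyl-4-[(4R)-6-methylhept-2-yn-4-yl]cyclohex-4-ene-1,3-dione
Conditions: propyne (excess, sealed), Cu(OAc)2·H2O (cat.), PINAP-type P,N ligand (cat.), sodium ascorbate (cat.), H2O, 0 °C; acidic work-up
Reagents that add atoms: propyne, CC#C
Why: Copper-catalysed enantioselective conjugate alkynylation of an alkylidene 1,3-dicarbonyl acceptor: the ligated copper propynylide should add to one face of the s-cis-locked enetrione and so set C1' as R, and the product is held as its stabilised enolate, which stops a second addition.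

Step 5
Reactants: 8 5-hydroxy-2,2,6,6-tetramethyl-4-[(4R)-6-methylhept-2-yn-4-yl]cyclohex-4-ene-1,3-dione
Product: 9 5-methoxy-2,2,6,6-tetramethyl-4-[(4R)-6-methylhept-2-yn-4-yl]cyclohex-4-ene-1,3-dione
Conditions: TMSCHN2, MeOH/toluene, 0 °C to rt
Reagents that add atoms: (trimethylsilyl)diazomethane, C[Si](C)(C)C=[N+]=[N-]
Why: O-Methylation of the acidic enol with a diazoalkane runs by proton transfer and SN2 on the diazonium carbon, so only oxygen is alkylated, and the two enol oxygens are equivalent by the local symmetry of ring A, so a single ether should form.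

Step 6
Reactants: 9 5-methoxy-2,2,6,6-tetramethyl-4-[(4R)-6-methylhept-2-yn-4-yl]cyclohex-4-ene-1,3-dione
Product: 11 4-[(2E,4R)-2-iodo-6-methylhept-2-en-4-yl]-5-methoxy-2,2,6,6-tetramethylcyclohex-4-ene-1,3-dione, via alkenylzirconocene 10 (not isolated)
Conditions: Cp2Zr(H)Cl (excess), THF, rt to 40 °C; then I2, −20 to 0 °C
Reagents that add atoms: iodine, II
Why: Hydrozirconation (Schwartz reagent) is a syn addition that excess reagent equilibrates to zirconium on the less hindered, methyl-bearing alkyne carbon, and iodinolysis goes with retention to the E iodide; both ring-A carbonyls are flanked by quaternary carbons (one is a vinylogous ester), which should keep their reduction slow.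

Step 7
Reactants: 4 (1R,5R)-6,6-dimethylbicyclo[3.2.0]heptan-2-one
Product: 13 (1R,5R)-6,6-dimethyl-2-(trimethylsilyloxy)bicyclo[3.2.0]hept-2-ene, via lithium enolate 12 (not isolated)
Conditions: LDA, THF, −78 °C; TMSCl, −78 °C to rt
Reagents that add atoms: chlorotrimethylsilane, C[Si](C)(C)Cl
Why: Kinetic enolisation followed by O-silylation: deprotonation should occur at the C3 methylene, because the other enolate would put a double bond at the four–five ring fusion.

Step 8
Reactants: 13 (1R,5R)-6,6-dimethyl-2-(trimethylsilyloxy)bicyclo[3.2.0]hept-2-ene; 11 4-[(2E,4R)-2-iodo-6-methylhept-2-en-4-yl]-5-methoxy-2,2,6,6-tetramethylcyclohex-4-ene-1,3-dione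
Product: 15 (1R,3S,5R)-3-exo-[(2E,4R)-4-(2-methoxy-3,3,5,5-tetramethyl-4,6-dioxocyclohex-1-en-1-yl)-6-methylhept-2-en-2-yl]-6,6-dimethylbicyclo[3.2.0]heptan-2-one, via tributyltin enolate 14 (not isolated)
Conditions: Pd(OAc)2 (cat.), P(t-Bu)3 (cat.), Bu3SnF, toluene, 80 °C
Reagents that add atoms: none
Why: Pd-catalysed α-alkenylation of a ketone through its tin enolate (silyl enol ether, Bu3SnF and an alkenyl halide): oxidative addition keeps the E geometry, the C-bound palladium enolate should form on the convex face so that reductive elimination sets C3 exo, and without strong base the product is not re-enolised, which protects C3, C1' and the β,γ-position of the alkene.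

Step 9
Reactants: 15 (1R,3S,5R)-3-exo-alkenyl-6,6-dimethylbicyclo[3.2.0]heptan-2-one (full name in step 8)
Product: 16 (1R,2R,3S,5R)-2-ethenyl-3-[(2E,4R)-4-(2-methoxy-3,3,5,5-tetramethyl-4,6-dioxocyclohex-1-en-1-yl)-6-methylhept-2-en-2-yl]-6,6-dimethylbicyclo[3.2.0]heptan-2-ol
Conditions: CH2=CHMgBr, anhydrous CeCl3, THF, −78 °C
Reagents that add atoms: vinylmagnesium bromide, C=C[Mg]Br
Why: 1,2-Addition of an organocerium reagent, which is nucleophilic but hardly basic, avoids enolisation of the β,γ-unsaturated ketone; attack should come from the convex face because the cyclobutane and its endo methyl cover the concave approach, which places vinyl exo and cis to the C3 alkenyl group, and the hindered ring-A carbonyls should not compete at −78 °C.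

Step 10
Reactants: 16 (1R,2R,3S,5R)-2-exo-ethenyl-3-exo-alkenyl-6,6-dimethylbicyclo[3.2.0]heptan-2-ol (full name in step 9)
Product: 20 (1R,5S,9S,3Z)-5-[(1R)-1-(2-methoxy-3,3,5,5-tetramethyl-4,6-dioxocyclohex-1-en-1-yl)-3-methylbutyl]-4,11,11-trimethylbicyclo[7.2.0]undec-3-en-8-one, via potassium alkoxide 17 (not isolated), via potassium enolate 18 (not isolated), via cis-fused ketone 19 (not isolated)
Conditions: KHMDS, 18-crown-6, THF, −78 to 0 °C; then t-BuOH, rt; AcOH
Reagents that add atoms: none
Why: Anionic oxy-Cope rearrangement: the crown-separated alkoxide 17 undergoes a [3,3] sigmatropic shift in which C5–C6 forms as C3–C8 breaks, giving enolate 18. The closest known reactions are the alkoxide-accelerated ring expansions of 1,2-dialkenylcycloalkanols to medium-ring enones and the boat Cope interconversion of cis-1,2-divinylcyclopentane with cis,cis-cyclonona-1,5-diene. No chain is cyclised: the nine-membered ring arises by four-atom expansion of the cyclopentane through the six-atom array C6–C7–C8···C3–C4–C5, so the closure is pericyclic and not an exo or endo ring closure. C5 is set by the exo configuration at C8 together with the E alkenyl geometry: in the endo-boat, which is the arrangement that a cis-1,2 pair on a five-membered ring reaches without twisting, H5 points inward and C1' outward, and suprafacial bonding should give 5S with a Z C3=C4 bond. C9 is then set thermodynamically by t-BuOK/t-BuOH equilibration next to the new ketone, the trans-fused bicyclo[7.2.0] ketone (9S) being the more stable. The step needs boat over chair and rearrangement over fragmentation; the first is secured by the cis-dialkenyl arrangement (either chair would have to place an E alkene or an E enolate in the ring), the second by release of bicyclo[3.2.0] strain and enolate formation.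

Step 11
Reactants: 20 trans-fused cyclononenone (full name in step 10)
Product: 21 8-oxo-15-nor-tomentodione B, the (1R,4R,5S,9S,1'R) pyran-fused ketone with the ring-A enol oxygen bonded to C4
Conditions: p-TsOH·H2O, toluene, 60 °C
Reagents that add atoms: water, O
Why: Acid-catalysed Markovnikov cycloetherification: protonation at C3 gives the tertiary C4 cation, a ring-A carbonyl oxygen closes the six-membered ring and the resulting oxocarbenium ion is hydrolysed with loss of methanol; the C5–C1' tether should deliver oxygen to the C4 face anti to C6 with H5 near the alkene plane (least A1,3 strain), which gives the trans-fused pyran (4R), and the step precedes methylenation because an exocyclic alkene would trap the cation across the ring.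

Step 12
Reactants: 21 8-oxo-15-nor-tomentodione B
Product: 22 Tomentodione B
Conditions: Ph3PCH3Br, KOt-Bu, THF, 0 °C to rt
Reagents that add atoms: methyltriphenylphosphonium bromide, C[P+](c1ccccc1)(c1ccccc1)c1ccccc1.[Br-]
Why: Wittig methylenation should occur only at the C8 ketone, since the ring-A ketone lies between two quaternary carbons and the other carbonyl is a vinylogous ester; C9 stays trans because that is its equilibrium configuration.

Compound list
1 | cyclopent-2-en-1-one | O=C1C=CCC1 | starting material
2 | isobutylene | C=C(C)C | starting material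
3 | rac-cis-6,6-dimethylbicyclo[3.2.0]heptan-2-one (1:1 pair of enantiomers) | O=C1CC[C@@H]2[C@H]1CC2(C)C.O=C1CC[C@H]2[C@@H]1CC2(C)C | intermediate
4 | (1R,5R)-6,6-dimethylbicyclo[3.2.0]heptan-2-one | O=C1CC[C@@H]2[C@H]1CC2(C)C | intermediate
5 | syncarpic acid | CC1(C)C(=O)CC(=O)C(C)(C)C1=O | starting material
6 | isovaleraldehyde | CC(C)CC=O | starting material
7 | 2-(3-methylbutylidene)-4,4,6,6-tetramethylcyclohexane-1,3,5-trione | CC(C)CC=C1C(=O)C(C)(C)C(=O)C(C)(C)C1=O | intermediate
8 | 5-hydroxy-2,2,6,6-tetramethyl-4-[(4R)-6-methylhept-2-yn-4-yl]cyclohex-4-ene-1,3-dione | CC#C[C@@H](CC(C)C)C1=C(O)C(C)(C)C(=O)C(C)(C)C1=O | intermediate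
9 | 5-methoxy-2,2,6,6-tetramethyl-4-[(4R)-6-methylhept-2-yn-4-yl]cyclohex-4-ene-1,3-dione | CC#C[C@@H](CC(C)C)C1=C(OC)C(C)(C)C(=O)C(C)(C)C1=O | intermediate
10 | chlorobis(cyclopentadienyl)[(2E,4R)-4-(2-methoxy-3,3,5,5-tetramethyl-4,6-dioxocyclohex-1-en-1-yl)-6-methylhept-2-en-2-yl]zirconium (Cp drawn η1) | C/C(=C\[C@@H](CC(C)C)C1=C(OC)C(C)(C)C(=O)C(C)(C)C1=O)[Zr](Cl)(C1C=CC=C1)C1C=CC=C1 | intermediate (not isolated)
11 | 4-[(2E,4R)-2-iodo-6-methylhept-2-en-4-yl]-5-methoxy-2,2,6,6-tetramethylcyclohex-4-ene-1,3-dione | I/C(C)=C/[C@@H](CC(C)C)C1=C(OC)C(C)(C)C(=O)C(C)(C)C1=O | intermediate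
12 | lithium (1R,5R)-6,6-dimethylbicyclo[3.2.0]hept-2-en-2-olate | [Li+].[O-]C1=CC[C@@H]2[C@H]1CC2(C)C | intermediate (not isolated)
13 | (1R,5R)-6,6-dimethyl-2-(trimethylsilyloxy)bicyclo[3.2.0]hept-2-ene | C[Si](C)(C)OC1=CC[C@@H]2[C@H]1CC2(C)C | intermediate
14 | (1R,5R)-6,6-dimethyl-2-(tributylstannyloxy)bicyclo[3.2.0]hept-2-ene | CCCC[Sn](CCCC)(CCCC)OC1=CC[C@@H]2[C@H]1CC2(C)C | intermediate (not isolated)
15 | (1R,3S,5R)-3-exo-[(2E,4R)-4-(2-methoxy-3,3,5,5-tetramethyl-4,6-dioxocyclohex-1-en-1-yl)-6-methylhept-2-en-2-yl]-6,6-dimethylbicyclo[3.2.0]heptan-2-one | O=C1[C@H](/C(C)=C/[C@@H](CC(C)C)C2=C(OC)C(C)(C)C(=O)C(C)(C)C2=O)C[C@@H]2[C@H]1CC2(C)C | intermediate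
16 | (1R,2R,3S,5R)-2-ethenyl-3-[(2E,4R)-4-(2-methoxy-3,3,5,5-tetramethyl-4,6-dioxocyclohex-1-en-1-yl)-6-methylhept-2-en-2-yl]-6,6-dimethylbicyclo[3.2.0]heptan-2-ol (vinyl and alkenyl exo, OH endo) | C=C[C@]1(O)[C@H](/C(C)=C/[C@@H](CC(C)C)C2=C(OC)C(C)(C)C(=O)C(C)(C)C2=O)C[C@@H]2[C@H]1CC2(C)C | intermediate
17 | potassium alkoxide of 16 | [K+].C=C[C@]1([O-])[C@H](/C(C)=C/[C@@H](CC(C)C)C2=C(OC)C(C)(C)C(=O)C(C)(C)C2=O)C[C@@H]2[C@H]1CC2(C)C | intermediate (not isolated)
18 | potassium C7=C8 enolate of the cis-fused (3Z)-cyclononenone | [K+].[O-]/C1=C/C[C@@H]([C@@H](CC(C)C)C2=C(OC)C(C)(C)C(=O)C(C)(C)C2=O)/C(C)=C\C[C@@H]2[C@H]1CC2(C)C | intermediate (not isolated)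
19 | (1R,5S,9R,3Z)-5-[(1R)-1-(2-methoxy-3,3,5,5-tetramethyl-4,6-dioxocyclohex-1-en-1-yl)-3-methylbutyl]-4,11,11-trimethylbicyclo[7.2.0]undec-3-en-8-one (cis-fused) | O=C1CC[C@@H]([C@@H](CC(C)C)C2=C(OC)C(C)(C)C(=O)C(C)(C)C2=O)/C(C)=C\C[C@@H]2[C@H]1CC2(C)C | intermediate (not isolated)
20 | (1R,5S,9S,3Z)-5-[(1R)-1-(2-methoxy-3,3,5,5-tetramethyl-4,6-dioxocyclohex-1-en-1-yl)-3-methylbutyl]-4,11,11-trimethylbicyclo[7.2.0]undec-3-en-8-one (trans-fused) | O=C1CC[C@@H]([C@@H](CC(C)C)C2=C(OC)C(C)(C)C(=O)C(C)(C)C2=O)/C(C)=C\C[C@@H]2[C@@H]1CC2(C)C | intermediate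
21 | 8-oxo-15-nor-tomentodione B, (1R,4R,5S,9S,1'R) | O=C1CC[C@H]2[C@@H](CC(C)C)C3=C(O[C@]2(C)CC[C@@H]2[C@@H]1CC2(C)C)C(C)(C)C(=O)C(C)(C)C3=O | intermediate
22 | Tomentodione B, (1R,4R,5S,9S,1'R) | C=C1CC[C@H]2[C@@H](CC(C)C)C3=C(O[C@]2(C)CC[C@@H]2[C@@H]1CC2(C)C)C(C)(C)C(=O)C(C)(C)C3=O | target

Total step count: 12. Longest linear sequence: 9 steps (steps 3, 4, 5, 6, 8, 9, 10, 11, 12, from syncarpic acid).

Steps most likely to fail

Step 10. The alkoxide may cleave C3–C8 heterolytically (allyl anion plus ketone, then ring-opened or [1,3]-shifted material). Part of the flux may pass through a chair and so give the C5 epimer. The crown-separated enolate may also add to the ring-A vinylogous ester before it is quenched. The fallback is the neutral variant, which has no charged intermediates. It sets out from 16: silylation (TMSOTf, 2,6-lutidine, CH2Cl2, −78 °C) should give the trimethylsilyl ether of 16, F1. Thermolysis in degassed o-xylene (sealed tube, about 180 °C) is a siloxy-Cope rearrangement through the same boat and should give the cis-fused trimethylsilyl enol ether F2. K2CO3 in MeOH then cleaves the silyl enol ether and equilibrates C9, which returns to the route at 20.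

Step 4. The copper propynylide of a gaseous alkyl alkyne may turn over slowly and with poor facial discrimination, and the acceptor may undergo retro-Knoevenagel hydrolysis in water before it is alkynylated. The fallback replaces catalysis by resolution. It sets out from 7: uncatalysed 1,4-addition of 1-propynylmagnesium bromide (THF, −78 °C) should give the racemic adduct rac-8, F3. Methylation with TMSCHN2 gives the racemic methyl ether rac-9, F4. Preparative chromatography on a chiral stationary phase then delivers the R enantiomer, which returns to the route at 9.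

Step 8. Oxidative addition and transmetalation with the hindered trisubstituted iodide may be slower than protodestannylation of the enolate and reduction of the iodide, and any enolisation of the product would erode the exo C3 configuration or move the alkene into conjugation. The fallback accepts the kinetic C3 epimer. It sets out from 4 and 11: direct Pd-catalysed α-alkenylation of the lithium enolate (LiHMDS, Pd2(dba)3, Q-Phos, toluene, rt) with a cold AcOH quench should protonate the product dienolate on the convex face and give the 3-endo epimer of 15, F5. Vinylcerium then adds on the convex face, now anti to the alkenyl group, to give the trans-dialkenyl carbinol F6. KHMDS/18-crown-6 followed by t-BuOH should take F6 through the only chair open to it to the (3E)-isomer of 20, F7, with the same 5S centre, because the exo C8 centre and the E alkenyl geometry again decide C5. TsOH·H2O protonates F7 to the same C4 cation, so the sequence returns to the route at 21.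

Further compounds
F1 | step 10 | trimethylsilyl ether of 16 | C=C[C@]1(O[Si](C)(C)C)[C@H](/C(C)=C/[C@@H](CC(C)C)C2=C(OC)C(C)(C)C(=O)C(C)(C)C2=O)C[C@@H]2[C@H]1CC2(C)C
F2 | step 10 | cis-fused (3Z)-8-(trimethylsilyloxy)bicyclo[7.2.0]undeca-3,7-diene bearing the C5 side chain | C[Si](C)(C)O/C1=C/C[C@@H]([C@@H](CC(C)C)C2=C(OC)C(C)(C)C(=O)C(C)(C)C2=O)/C(C)=C\C[C@@H]2[C@H]1CC2(C)C
F3 | step 4 | rac-8 (racemic at C1') | CC#CC(CC(C)C)C1=C(O)C(C)(C)C(=O)C(C)(C)C1=O
F4 | step 4 | rac-9 (racemic at C1') | CC#CC(CC(C)C)C1=C(OC)C(C)(C)C(=O)C(C)(C)C1=O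
F5 | step 8 | (1R,3R,5R)-3-endo epimer of 15 | O=C1[C@@H](/C(C)=C/[C@@H](CC(C)C)C2=C(OC)C(C)(C)C(=O)C(C)(C)C2=O)C[C@@H]2[C@H]1CC2(C)C
F6 | step 8 | (1R,2R,3R,5R)-2-exo-ethenyl-3-endo-alkenyl epimer of 16 | C=C[C@]1(O)[C@@H](/C(C)=C/[C@@H](CC(C)C)C2=C(OC)C(C)(C)C(=O)C(C)(C)C2=O)C[C@@H]2[C@H]1CC2(C)C
F7 | step 8 | (1R,5S,9S,3E)-isomer of 20 | O=C1CC[C@@H]([C@@H](CC(C)C)C2=C(OC)C(C)(C)C(=O)C(C)(C)C2=O)/C(C)=C/C[C@@H]2[C@@H]1CC2(C)C
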